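## The problem

The target is an unsymmetrical biflavonoid. A (2S)-5,7,4'-trihydroxyflavanone (naringenin unit) and a (2R,3R)-3,5,7,4'-tetrahydroxyflavanone (aromadendrin unit) are joined by one aryl–aryl bond between C3' and C3''', the ring B carbons ortho to the two 4'-hydroxyls. There are three stereocentres: C2 of the flavanone and the trans pair C2''/C3'' of the dihydroflavonol. Within the dihydroflavonol, C3'' can hold C2'' trans thermodynamically, but the biaryl insulates the two heterocycles, so neither can direct the other and each must arrive with its configuration. Both heterocycles are fragile to base: the flavanone loses C2 by opening to the 2'-hydroxychalcone (through the C3 enolate or, once the 4'-phenol is ionised, through a quinone methide), and the dihydroflavonol epimerises and oxidises under the same conditions; dilute acid is tolerated better. Seven hydroxyls of graded reactivity must be told apart (7-OH most acidic, then 4'-OH, the chelated 5-OH, the aliphatic 3''-OH), and the phloroglucinol-type rings A outrun the rings B in electrophilic substitution and also trap one-carbon electrophiles. The biaryl bond joins two carbons of like polarity, so an untethered union must solve cross- versus homo-coupling and regiochemistry together. The enabling feature is the array O4'–C4'–C3'···C3'''–C4'''–O4''': one CH2 between the two phenolic oxygens turns the coupling into closure of a seven-membered dibenzo[d,f][1,3]dioxepine, and with only these two ortho substituents the new axis is not a stereogenic element.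

## Retrosynthesis

**18 from 17.** Only five O–acyl bonds are cut: four aryl acetates on the rings A and one acetate on O3''. Esters are chosen over ethers because they come off by acid-catalysed methanolysis, the medium in which C2, C2'' and C3'' are safest. The same esters are needed earlier to switch off the rings A. The forward step asks only for transesterification.

**17 from 16.** The CH2 between O4' and O4''' is put back, so two aryl O–C bonds are cut in the forward sense. A diaryl formal resists dilute acid, so its removal is planned as a separate Lewis-acid cleavage on pentaacetate 16. With the rings A still acylated, the released one-carbon electrophile cannot add to a phloroglucinol ring. The precursor is no simpler in atom count, but it is the compound in which the biaryl bond is part of a ring.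

**16 from 15 (key cut).** The C3'–C3''' bond is cut to give the bis(aryl iodide) 15. This is the only bond that joins two intact flavonoid skeletons, so cutting it returns all three stereocentres and both oxidation patterns to purchasable natural products. Cuts inside either heterocycle would mean building a chalcone and a new stereocentre. An untethered cross-coupling would need one ring B as a nucleophile, made under base on an acetylated polyphenol, and would still have to fight homo-coupling at a hindered ortho-oxygenated site. The tether makes both carbons electrophilic partners of one metal centre, fixes the hetero-pairing and fixes the regiochemistry. The forward reaction must join two aryl iodides under neutral conditions that spare ketones, esters and an acetal.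

**15 from 6 and 14; 14 from 13; 13 from 12.** One O–CH2 bond of the formal is cut, giving iodophenol 6 and chloromethyl ether 14. An unsymmetrical formal cannot be made cleanly by double alkylation of two phenols with a dihalomethane: a statistical mixture of three formals would result, and the carbonate needed would open the flavanone and transfer the activated 7-acetate. The CH2 is therefore attached to one half first, as O,S-acetal 13, then converted to chloride 14 and coupled under amine-base conditions of the kind used for alkoxymethyl protection of phenols. The aromadendrin half carries the CH2 because it has no enolisable methylene next to its ketone, so it is the safer partner for the chlorination.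

**6 from 5; 12 from 11.** The C–I bonds are cut. Iodination must go to ring B, ortho to the 4'-oxygen. This is only expected when the 4'-hydroxyl is free and both ring A oxygens are acylated, which leaves ring B as the sole phenol in the molecule. The forward step asks for mono-iodination of a para-substituted phenol.

**5 from 4, 3, 2 and 1; 11 from 10, 9, 8 and 7.** Only protecting-group bonds are cut. Direct acylation cannot leave O4' free, because 7-OH reacts first and 4'-OH second. O4' is therefore parked as a silyl ether. Bis-silylation of the two reactive phenols (2, 8) is followed by selective methanolysis of the much more labile 7-O-silyl ether (3, 9). Exhaustive acetylation follows (4, 10), which on the aromadendrin side also covers O3'' and saves a separate protection there. Fluoride then releases the phenols 5 and 11. The starting points are (2S)-naringenin 1 and (2R,3R)-aromadendrin 7.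

## Roads not taken

**Alternative 1:** The cut is through the C3–C4 bonds of both pyran rings. The precursor is tetraene A1, a preformed biaryl whose two benzylic carbons each carry a vinyl group and an ether link to a 2-vinyl-3,5-bis(benzyloxy)phenyl ring. A ruthenium alkylidene metathesis catalyst would close both rings C in one operation to the bis(flav-3-ene) A2.
- Merits: the biaryl is made early on simple arenes by routine cross-coupling; both heterocycles form together; benzyl ethers are robust and leave by neutral hydrogenolysis; no diaryl formal has to be cleaved. In these respects it is better than the chosen plan.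
- Weak points: the two flavene units of A2 are constitutionally identical, yet one must become a 4-ketone without oxygen at C3 and the other a trans-3-hydroxy-4-ketone. No reagent can tell them apart, so the oxidation would be statistical, or the halves would have to be built one after another and the double closure given up. Flav-3-enes do not oxidise directly to 4-ketones, since hydroboration places oxygen at C3. 2-Aryl-2H-chromenes with electron-rich rings A can lose C2 by reversible electrocyclic opening and ionise readily in acid. The two enantioenriched 1-arylallyl aryl ethers in A1 must be set by substitution at an ionisable benzylic allylic carbon.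
- Comparison: the chosen plan has a harder protecting-group problem and a less routine bond-forming step. Against that it sets both oxidation patterns and all three stereocentres bought and already differentiated in 1 and 7, and a much shorter sequence.

**Alternative 2:** The cut removes two ring C–C bonds of one ring B. The 2-aryl-1-methoxy-3-silyloxybutadiene A3 and ethyl propiolate A4 would combine in a [4+2] cycloaddition, and loss of methanol from the adduct would give the biaryl ester A5.
- Merits: the ortho,ortho'-dioxygenated biaryl is fixed by construction, since the aryl–aryl bond already exists as an aryl–vinyl bond in A3. The two halves carry different handles (ester and bromide) and different oxygen protection (silyl and methoxymethyl), so they can be elaborated in turn. This is the differentiation Alternative 1 lacks, and it avoids the silyl relay the chosen plan needs to free O4'. No late organometallic step on a complex substrate is required.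
- Weak points: A5 is a simple biaryl with none of the three stereocentres, no ring A and no ring C. A comparably differentiated biaryl is available in one standard cross-coupling, so the cycloaddition solves an easy problem. The hard work remains: two chalcone-type constructions, an enantioselective oxa-Michael closure for the (2S)-flavanone (a reaction of narrow scope on 5,7-dioxygenated systems whose product racemises by the reverse reaction), and an asymmetric epoxidation and cyclisation for the dihydroflavonol, the second carried out while the first heterocycle must survive base.
- Comparison: Alternative 2 is independent of natural-product supply and controls from the start which oxygen is which. The chosen plan answers with no enantioselective step at all and roughly half the step count.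

**Alternative 3:** The cut is through O1''–C8a'' and C4''–C4a'' of the dihydroflavonol, so ring A is added to a three-carbon acid. Fluoride would release an aryne from silyl triflate A6; the acetonide-protected (2R,3S)-dihydroxy acid A7 would add through oxygen, and acyl transfer to the aryl anion would give the 2-hydroxyaryl ketone A8.
- Merits: the dihydroflavonol stereocentres come from a dependable asymmetric dihydroxylation of a cinnamate and travel as a trans acetonide. The alkoxy group directs the aryne addition to the 2-hydroxy-4,6-dioxygenated ketone pattern. No chalcone is involved on this half. It does not depend on 7, the scarcer of the two natural products, which is a real advantage over the chosen plan.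
- Weak points: only the dihydroflavonol half is addressed. The flavanone half would have to grow from the aryl chloride of A8, a poor handle, through a chalcone and an asymmetric cyclisation, with the epimerisable α-oxygenated ketone present. Closing ring C from A8 needs an invertive displacement at a benzylic carbon para to an alkoxy group by a hindered, hydrogen-bonded phenol, where ionisation would mix cis and trans isomers. Protonation of the aryl anion before acyl transfer would give the aryl ester in place of the ketone.
- Comparison: Alternative 3 gives better stereochemical self-sufficiency on one half. The chosen plan sets against it a single convergent bond formation that finishes both halves at once.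

Key step: step 11

Assumption: (2S)-naringenin and (2R,3R)-aromadendrin [(+)-dihydrokaempferol] are taken as commercially available single enantiomers; locants follow biflavonoid usage (3' on the flavanone ring B, 3''' on the dihydroflavonol ring B, C2''/C3'' for the dihydroflavonol stereocentres).

## Route

Step 1
Reactants: 1 (2S)-naringenin
Product: 3 (2S)-4'-O-(tert-butyldimethylsilyl)naringenin, via 7,4'-bis-O-TBS-naringenin 2 (not isolated)
Conditions: TBSCl (2.3 equiv), imidazole, DMF, 0 °C to rt; extractive work-up; then K2CO3 (0.3 equiv), MeOH–THF, 0 °C; AcOH quench
Reagents that add atoms: tert-butyldimethylsilyl chloride, CC(C)(C)[Si](C)(C)Cl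
Why: Imidazole-promoted phenol silylation takes the two free phenols and leaves the chelated 5-OH; the 7-O-silyl ether, whose phenoxide is stabilised by the para carbonyl, is then solvolysed selectively (aryl silyl ether methanolysis). With O4' blocked and ring A present as an electron-rich 7-phenoxide, neither the quinone methide nor the enolate route to the chalcone is open, so C2 should hold.

Step 2
Reactants: 3 (2S)-4'-O-(tert-butyldimethylsilyl)naringenin
Product: 4 (2S)-5,7-di-O-acetyl-4'-O-(tert-butyldimethylsilyl)naringenin
Conditions: Ac2O, pyridine, DMAP (cat.), CH2Cl2, 0 °C to rt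
Reagents that add atoms: acetic anhydride, CC(=O)OC(C)=O
Why: DMAP-catalysed O-acylation esterifies 7-OH and the chelated 5-OH; the unactivated 4'-O-silyl ether is inert, and at room temperature the flavanone is not opened by pyridine.

Step 3
Reactants: 4 (2S)-5,7-di-O-acetyl-4'-O-(tert-butyldimethylsilyl)naringenin
Product: 5 (2S)-5,7-di-O-acetylnaringenin
Conditions: HF·pyridine, THF–pyridine, 0 °C to rt
Reagents that add atoms: none
Why: Fluoride-driven cleavage of the aryl silyl ether under acidic conditions; no phenoxide is generated, so the activated aryl acetates neither cleave nor migrate.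

Step 4
Reactants: 5 (2S)-5,7-di-O-acetylnaringenin
Product: 6 (2S)-5,7-di-O-acetyl-3'-iodonaringenin
Conditions: NIS (1.0 equiv), CF3CO2H (cat.), MeCN, 0 °C
Reagents that add atoms: N-iodosuccinimide, O=C1CCC(=O)N1I
Why: Electrophilic aromatic iodination ortho to the only free phenol (para position blocked); ring A is deactivated by two acetoxy groups and the acyl group, and one equivalent of reagent at low temperature should limit 3',5'-diiodination.

Step 5
Reactants: 7 (2R,3R)-aromadendrin
Product: 9 (2R,3R)-4'-O-(tert-butyldimethylsilyl)aromadendrin, via 7,4'-bis-O-TBS-aromadendrin 8 (not isolated)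
Conditions: TBSCl (2.2 equiv), imidazole, DMF, 0 °C; extractive work-up; then K2CO3 (0.3 equiv), MeOH–THF, 0 °C, Ar; AcOH quench
Reagents that add atoms: tert-butyldimethylsilyl chloride, CC(C)(C)[Si](C)(C)Cl
Why: Same phenol silylation and selective 7-O-desilylation as in step 1; the hindered, hydrogen-bonded 3-OH should react more slowly than the phenols with limited silyl chloride at 0 °C, and the short, cold carbonate treatment on the 4'-O-blocked substrate leaves no quinone methide route to C2'' epimerisation.

Step 6
Reactants: 9 (2R,3R)-4'-O-(tert-butyldimethylsilyl)aromadendrin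
Product: 10 (2R,3R)-3,5,7-tri-O-acetyl-4'-O-(tert-butyldimethylsilyl)aromadendrin
Conditions: Ac2O, pyridine, DMAP (cat.), CH2Cl2, 0 °C to rt
Reagents that add atoms: acetic anhydride, CC(=O)OC(C)=O
Why: DMAP-catalysed acylation esterifies 7-OH, the chelated 5-OH and the secondary 3-OH in one operation, so the 3-acetate serves in place of a separate protecting group; C2–H and the equatorial 3-acetate are not antiperiplanar, so elimination is not expected.

Step 7
Reactants: 10 (2R,3R)-3,5,7-tri-O-acetyl-4'-O-(tert-butyldimethylsilyl)aromadendrin
Product: 11 (2R,3R)-3,5,7-tri-O-acetylaromadendrin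
Conditions: HF·pyridine, THF–pyridine, 0 °C to rt
Reagents that add atoms: none
Why: Acidic fluoride cleavage of the aryl silyl ether, as in step 3; the esters are untouched.

Step 8
Reactants: 11 (2R,3R)-3,5,7-tri-O-acetylaromadendrin
Product: 12 (2R,3R)-3,5,7-tri-O-acetyl-3'-iodoaromadendrin
Conditions: NIS (1.0 equiv), CF3CO2H (cat.), MeCN, 0 °C
Reagents that add atoms: N-iodosuccinimide, O=C1CCC(=O)N1I
Why: Electrophilic iodination ortho to the free 4'-phenol, as in step 4, with ring A switched off by acylation.

Step 9
Reactants: 12 (2R,3R)-3,5,7-tri-O-acetyl-3'-iodoaromadendrin
Product: 13 (2R,3R)-3,5,7-tri-O-acetyl-3'-iodo-4'-O-(methylthiomethyl)aromadendrin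
Conditions: MeSCH2Cl, AgNO3, Et3N, toluene, rt, dark
Reagents that add atoms: chloromethyl methyl sulfide, CSCCl
Why: Methylthiomethyl ether formation by silver-assisted chloride abstraction; the thionium-type electrophile needs only an amine base, so no free phenoxide is present to attack the activated 7-acetate or to trigger ring opening.

Step 10
Reactants: 13 (2R,3R)-3,5,7-tri-O-acetyl-3'-iodo-4'-O-(methylthiomethyl)aromadendrin; 6 (2S)-5,7-di-O-acetyl-3'-iodonaringenin
Product: 15 mixed formal in which one CH2 links O4' of 6 and O4' of 12, via chloromethyl ether 14 (not isolated)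
Conditions: SO2Cl2 (1.0 equiv), CH2Cl2, −78 to 0 °C; volatiles removed in vacuo; then 6, iPr2NEt, Bu4NI (cat.), CH2Cl2, 0 °C to rt
Reagents that add atoms: none
Why: Chlorinolysis of the O,S-acetal (chlorosulfonium, then oxocarbenium, then chloride) gives the aryl chloromethyl ether, which alkylates the iodophenol in a Williamson-type reaction under the amine-base conditions used for alkoxymethyl protection. Building the formal one C–O bond at a time excludes the symmetrical formals, and the sulfide reacts with the chlorinating agent far faster than the aryl iodide or the non-enolisable ketone side.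

Step 11
Reactants: 15 mixed formal in which one CH2 links O4' of 6 and O4' of 12
Product: 16 2-[(2S)-5,7-diacetoxy-4-oxochroman-2-yl]-10-[(2R,3R)-3,5,7-triacetoxy-4-oxochroman-2-yl]dibenzo[d,f][1,3]dioxepine
Conditions: Ni(cod)2 (2.2 equiv), PPh3 (4.4 equiv), DMF, 50 °C, Ar; 15 added slowly to a final concentration of about 0.005 M
Reagents that add atoms: none
Why: This is an Ullmann-type reductive biaryl coupling mediated by phosphine-ligated zerovalent nickel, the known intramolecular coupling of tethered bis(aryl iodides). One C–I bond adds oxidatively to give an aryl(iodo) complex of divalent nickel; the second C–I bond, held close by the O–CH2–O tether, is engaged within the same molecule (by a second oxidative addition with aryl transfer, or through the monovalent/trivalent nickel manifold) to give a diarylnickel chelate with nickel in an eight-membered ring. Reductive elimination then forms C3'–C3''' and leaves NiI2. The ring closed is the seven-membered 1,3-dioxepine; it is closed by C(sp2)–C(sp2) reductive elimination with extrusion of nickel from the eight-membered metallacycle, not by a nucleophilic cyclisation. No stereocentre is created, and the bridged axis, with only the two tethered oxygens ortho to it, inverts freely, so one compound is expected. Hetero- over homo-coupling and the C3'/C3''' regiochemistry are fixed by the covalent tether and by the iodines ortho to the tethered oxygens. Cyclisation over oligomerisation and hydrodeiodination is served by slow addition at high dilution, the aprotic medium and the absence of any free hydroxyl. Ketones, aryl and alkyl acetates and the acetal are inert to the reagent at 50 °C, and the neutral medium leaves C2, C2'' and C3'' untouched.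

Step 12
Reactants: 16 2-[(2S)-5,7-diacetoxy-4-oxochroman-2-yl]-10-[(2R,3R)-3,5,7-triacetoxy-4-oxochroman-2-yl]dibenzo[d,f][1,3]dioxepine
Product: 17 3',3'''-linked naringenin–aromadendrin 5,7,3'',5'',7''-pentaacetate with free 4'- and 4'''-hydroxyls
Conditions: BCl3 (excess), CH2Cl2, −78 to −20 °C; then aqueous phosphate buffer, 0 °C
Reagents that add atoms: none
Why: Boron trihalide cleavage of an aryl methylene acetal, as used for methylenedioxyarenes: boron binds an acetal oxygen, chloride opens the strained seven-membered acetal to an aryl dichloroborinate and an aryl chloromethyl ether, and both hydrolyse on work-up with loss of formaldehyde. The rings A are still acylated and the medium is aprotic and cold, so the one-carbon electrophile has no nucleophilic arene to attack and the benzylic C–O bonds of the heterocycles should not ionise.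

Step 13
Reactants: 17 3',3'''-linked naringenin–aromadendrin 5,7,3'',5'',7''-pentaacetate with free 4'- and 4'''-hydroxyls
Product: 18 (2S)-naringenin-(3'→3''')-(2R,3R)-aromadendrin (the target)
Conditions: HCl in MeOH (about 1 M, from AcCl), rt to 40 °C
Reagents that add atoms: none
Why: Acid-catalysed transesterification removes the four aryl acetates and the secondary 3''-acetate as methyl acetate; under acid neither the enolate nor the quinone methide pathway to ring opening operates, so the three stereocentres are retained.

## Compound list

1 | (2S)-naringenin, (2S)-5,7-dihydroxy-2-(4-hydroxyphenyl)chroman-4-one | O=C1C[C@@H](c2ccc(O)cc2)Oc2cc(O)cc(O)c21 | starting material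
2 | (2S)-7,4'-bis-O-(tert-butyldimethylsilyl)naringenin (5-OH free) | O=C1C[C@@H](c2ccc(O[Si](C)(C)C(C)(C)C)cc2)Oc2cc(O[Si](C)(C)C(C)(C)C)cc(O)c21 | intermediate (not isolated)
3 | (2S)-4'-O-(tert-butyldimethylsilyl)naringenin (5-OH and 7-OH free) | O=C1C[C@@H](c2ccc(O[Si](C)(C)C(C)(C)C)cc2)Oc2cc(O)cc(O)c21 | intermediate
4 | (2S)-5,7-di-O-acetyl-4'-O-(tert-butyldimethylsilyl)naringenin | O=C1C[C@@H](c2ccc(O[Si](C)(C)C(C)(C)C)cc2)Oc2cc(OC(C)=O)cc(OC(C)=O)c21 | intermediate
5 | (2S)-5,7-di-O-acetylnaringenin (4'-OH free) | O=C1C[C@@H](c2ccc(O)cc2)Oc2cc(OC(C)=O)cc(OC(C)=O)c21 | intermediate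
6 | (2S)-5,7-di-O-acetyl-3'-iodonaringenin, (2S)-5,7-diacetoxy-2-(4-hydroxy-3-iodophenyl)chroman-4-one | O=C1C[C@@H](c2ccc(O)c(I)c2)Oc2cc(OC(C)=O)cc(OC(C)=O)c21 | intermediate
7 | (2R,3R)-aromadendrin, (2R,3R)-3,5,7-trihydroxy-2-(4-hydroxyphenyl)chroman-4-one | Oc1ccc(cc1)[C@H]1Oc2cc(O)cc(O)c2C(=O)[C@@H]1O | starting material
8 | (2R,3R)-7,4'-bis-O-(tert-butyldimethylsilyl)aromadendrin (3-OH and 5-OH free) | CC(C)(C)[Si](C)(C)Oc1ccc(cc1)[C@H]1Oc2cc(O[Si](C)(C)C(C)(C)C)cc(O)c2C(=O)[C@@H]1O | intermediate (not isolated)
9 | (2R,3R)-4'-O-(tert-butyldimethylsilyl)aromadendrin | CC(C)(C)[Si](C)(C)Oc1ccc(cc1)[C@H]1Oc2cc(O)cc(O)c2C(=O)[C@@H]1O | intermediate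
10 | (2R,3R)-3,5,7-tri-O-acetyl-4'-O-(tert-butyldimethylsilyl)aromadendrin | CC(C)(C)[Si](C)(C)Oc1ccc(cc1)[C@H]1Oc2cc(OC(C)=O)cc(OC(C)=O)c2C(=O)[C@@H]1OC(C)=O | intermediate
11 | (2R,3R)-3,5,7-tri-O-acetylaromadendrin (4'-OH free) | Oc1ccc(cc1)[C@H]1Oc2cc(OC(C)=O)cc(OC(C)=O)c2C(=O)[C@@H]1OC(C)=O | intermediate
12 | (2R,3R)-3,5,7-tri-O-acetyl-3'-iodoaromadendrin | Oc1ccc(cc1I)[C@H]1Oc2cc(OC(C)=O)cc(OC(C)=O)c2C(=O)[C@@H]1OC(C)=O | intermediate
13 | (2R,3R)-3,5,7-tri-O-acetyl-3'-iodo-4'-O-(methylthiomethyl)aromadendrin | CSCOc1ccc(cc1I)[C@H]1Oc2cc(OC(C)=O)cc(OC(C)=O)c2C(=O)[C@@H]1OC(C)=O | intermediate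
14 | (2R,3R)-3,5,7-tri-O-acetyl-4'-O-(chloromethyl)-3'-iodoaromadendrin | ClCOc1ccc(cc1I)[C@H]1Oc2cc(OC(C)=O)cc(OC(C)=O)c2C(=O)[C@@H]1OC(C)=O | intermediate (not isolated)
15 | mixed formal: (2S)-5,7-diacetoxy-2-(3-iodo-4-{[2-iodo-4-((2R,3R)-3,5,7-triacetoxy-4-oxochroman-2-yl)phenoxy]methoxy}phenyl)chroman-4-one | O=C1C[C@@H](c2ccc(OCOc3ccc(cc3I)[C@H]3Oc4cc(OC(C)=O)cc(OC(C)=O)c4C(=O)[C@@H]3OC(C)=O)c(I)c2)Oc2cc(OC(C)=O)cc(OC(C)=O)c21 | intermediate (key-step precursor)
16 | methylene-bridged pentaacetate: 2-[(2S)-5,7-diacetoxy-4-oxochroman-2-yl]-10-[(2R,3R)-3,5,7-triacetoxy-4-oxochroman-2-yl]dibenzo[d,f][1,3]dioxepine | O=C1C[C@@H](c2ccc3OCOc4ccc(cc4-c3c2)[C@H]2Oc3cc(OC(C)=O)cc(OC(C)=O)c3C(=O)[C@@H]2OC(C)=O)Oc2cc(OC(C)=O)cc(OC(C)=O)c21 | intermediate (key-step product)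
17 | 3',3'''-linked (2S)-naringenin–(2R,3R)-aromadendrin 5,7,3'',5'',7''-pentaacetate (4'-OH and 4'''-OH free) | O=C1C[C@@H](c2ccc(O)c(-c3cc([C@H]4Oc5cc(OC(C)=O)cc(OC(C)=O)c5C(=O)[C@@H]4OC(C)=O)ccc3O)c2)Oc2cc(OC(C)=O)cc(OC(C)=O)c21 | intermediate
18 | (2S)-naringenin-(3'→3''')-(2R,3R)-aromadendrin | O=C1C[C@@H](c2ccc(O)c(-c3cc([C@H]4Oc5cc(O)cc(O)c5C(=O)[C@@H]4O)ccc3O)c2)Oc2cc(O)cc(O)c21 | target

## Step count and least certain steps

Total step count: 13. Longest linear sequence: 9 steps (steps 5 to 13, from 7); the naringenin branch (steps 1 to 4) joins at step 10.

**Step 11 (key step).** The likeliest failure is protonolysis of the arylnickel intermediates (hydrodeiodination) or intermolecular coupling outrunning the closure. Reductive elimination from a medium-ring diarylnickel species can be slow, and the enolisable C3 methylene is an internal proton source. The fallback gives the two ring B carbons opposite polarity before tethering. From iodophenol 6, palladium-catalysed stannylation [Pd(PPh3)4, Me3SnSnMe3, toluene, 90 °C] would give (2S)-5,7-di-O-acetyl-3'-(trimethylstannyl)naringenin F1. Alkylation of F1 with chloromethyl ether 14 under the conditions of step 10 would give the mixed formal carrying iodine on the dihydroflavonol ring B and the stannyl group on the flavanone ring B, F2. An intramolecular Stille coupling [Pd2(dba)3, AsPh3, CuI, DMF, 60 °C] would close the dioxepine and return to the route at 16.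

**Step 10.** The likeliest failures are over-reaction of the chlorinating agent (oxidation at iodine or ring chlorination), hydrolysis of 14 before it meets the phenol, and acetyl transfer onto the phenol if the alkylation is slow. The fallback avoids the chloride altogether: O,S-acetal 13 and phenol 6 would be combined directly under thiophilic activation, as in thioglycoside chemistry, using dimethyl(methylthio)sulfonium triflate with 2,6-di-tert-butyl-4-methylpyridine and 4 Å sieves in CH2Cl2 at −20 °C. It sets out from 13 and comes back at 15 without any new compound.

**Step 9.** The likeliest failure is migration of the activated 7-acetyl group to the 4'-oxygen once the iodophenol is even partly ionised by the amine, with C-alkylation at C5' as a second risk. The fallback removes the base. From 12, N,O-bis(trimethylsilyl)acetamide in CH2Cl2 would give (2R,3R)-3,5,7-tri-O-acetyl-3'-iodo-4'-O-(trimethylsilyl)aromadendrin F3. Alkylation of this silyl ether with chloromethyl methyl sulfide promoted by AgOTf, buffered with 2,6-di-tert-butyl-4-methylpyridine, would return to the route at 13.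

**Step 12.** The likeliest failure is ionisation of the benzylic C2–O1 and C2''–O1'' bonds by the Lewis acid, causing epimerisation or opening to chalcones, or cleavage that stalls. The fallback is a Brønsted-acid solvolysis: from 16, prolonged heating in methanolic HCl (about 3 M, 60 °C) would remove the acetal carbon as dimethoxymethane and the acetates as methyl acetate in one operation. It returns directly at 18 and bypasses 17; the solvent methanol traps the one-carbon cation before the freed rings A can.

**Step 5.** The likeliest failure is loss of selectivity in the silyl relay: silylation of the 3-hydroxyl, incomplete discrimination between the two aryl silyl ethers, or base-induced isomerisation of the dihydroflavonol during the carbonate treatment. The fallback reverses the order and uses the higher acidity of 7-OH. From 7, one equivalent of Ac2O in pyridine at −20 °C would give (2R,3R)-7-O-acetylaromadendrin F4; TBSCl and imidazole would silylate the remaining reactive phenol to give (2R,3R)-7-O-acetyl-4'-O-(tert-butyldimethylsilyl)aromadendrin F5; Ac2O with DMAP would then acetylate O3 and O5 and come back at 10.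

## Further compounds

F1 | step 11 | (2S)-5,7-di-O-acetyl-3'-(trimethylstannyl)naringenin | O=C1C[C@@H](c2ccc(O)c([Sn](C)(C)C)c2)Oc2cc(OC(C)=O)cc(OC(C)=O)c21
F2 | step 11 | mixed formal of F1 and 12 (CH2 between the two 4'-oxygens; iodine on the dihydroflavonol ring B, trimethylstannyl on the flavanone ring B) | O=C1C[C@@H](c2ccc(OCOc3ccc(cc3I)[C@H]3Oc4cc(OC(C)=O)cc(OC(C)=O)c4C(=O)[C@@H]3OC(C)=O)c([Sn](C)(C)C)c2)Oc2cc(OC(C)=O)cc(OC(C)=O)c21
F0 | step 10 | none | none
F3 | step 9 | (2R,3R)-3,5,7-tri-O-acetyl-3'-iodo-4'-O-(trimethylsilyl)aromadendrin | C[Si](C)(C)Oc1ccc(cc1I)[C@H]1Oc2cc(OC(C)=O)cc(OC(C)=O)c2C(=O)[C@@H]1OC(C)=O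
F0 | step 12 | none | none
F4 | step 5 | (2R,3R)-7-O-acetylaromadendrin | Oc1ccc(cc1)[C@H]1Oc2cc(OC(C)=O)cc(O)c2C(=O)[C@@H]1O
F5 | step 5 | (2R,3R)-7-O-acetyl-4'-O-(tert-butyldimethylsilyl)aromadendrin | CC(C)(C)[Si](C)(C)Oc1ccc(cc1)[C@H]1Oc2cc(OC(C)=O)cc(O)c2C(=O)[C@@H]1O
A1 | alternative 1 | tetraene: biaryl bis(1-arylallyl) ether of two 3,5-bis(benzyloxy)-2-vinylphenols | C=C[C@@H](c1ccc(OCc2ccccc2)c(c1)-c1cc(ccc1OCc1ccccc1)[C@H](C=C)Oc1cc(OCc2ccccc2)cc(OCc2ccccc2)c1C=C)Oc1cc(OCc2ccccc2)cc(OCc2ccccc2)c1C=C
A2 | alternative 1 | (2S,2''S)-hexa-O-benzyl bis(flav-3-ene) | C1=C[C@@H](c2ccc(OCc3ccccc3)c(c2)-c2cc(ccc2OCc2ccccc2)[C@@H]2C=Cc3c(OCc4ccccc4)cc(OCc4ccccc4)cc3O2)Oc2cc(OCc3ccccc3)cc(OCc3ccccc3)c21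
A3 | alternative 2 | (E)-2-[5-bromo-2-(methoxymethoxy)phenyl]-3-(tert-butyldimethylsilyloxy)-1-methoxybuta-1,3-diene | CO/C=C(\c1cc(Br)ccc1OCOC)C(=C)O[Si](C)(C)C(C)(C)C
A4 | alternative 2 | ethyl propiolate | C#CC(=O)OCC
A5 | alternative 2 | ethyl 3-[5-bromo-2-(methoxymethoxy)phenyl]-4-(tert-butyldimethylsilyloxy)benzoate | CCOC(=O)c1ccc(O[Si](C)(C)C(C)(C)C)c(c1)-c1cc(Br)ccc1OCOC
A6 | alternative 3 | 3,5-bis(benzyloxy)-2-(trimethylsilyl)phenyl trifluoromethanesulfonate | C[Si](C)(C)c1c(OS(=O)(=O)C(F)(F)F)cc(OCc2ccccc2)cc1OCc1ccccc1
A7 | alternative 3 | (4R,5S)-5-{4-(benzyloxy)-3-[2-(benzyloxy)-5-chlorophenyl]phenyl}-2,2-dimethyl-1,3-dioxolane-4-carboxylic acid | OC(=O)[C@@H]1OC(C)(C)O[C@H]1c1ccc(OCc2ccccc2)c(c1)-c1cc(Cl)ccc1OCc1ccccc1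
A8 | alternative 3 | [2,4-bis(benzyloxy)-6-hydroxyphenyl] ketone of the trans acetonide, (4R,5S)-configured | Oc1cc(OCc2ccccc2)cc(OCc2ccccc2)c1C(=O)[C@@H]1OC(C)(C)O[C@H]1c1ccc(OCc2ccccc2)c(c1)-c1cc(Cl)ccc1OCc1ccccc1
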